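**Retrosynthetic overview**
1. Target 44 ⇐ triol 41 (MnO2 allylic oxidation/lactonisation C12→O8, α-methylene-γ-lactone closed last) ⇐ butenolide 40 ⇐ triol 37 (oxidative lactonisation C15→O6); both lactone carbonyls travel as silyl-protected allylic CH2OH groups.
2. Ten-membered carbocycle ⇐ intramolecular Nozaki–Hiyama–Kishi closure of C3–C4 in iodo-aldehyde 32; C3 is then set by oxidation/CBS reduction and acylated.
3. Vinyl iodide part (C4, C5, C15) ⇐ Weinreb amide 20 + trimethylsilylacetylene, 1,3-anti reduction (C6), ClCO2Me, Pd-catalysed hydrostannation/iodination.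
4. Fragment union: Evans syn-aldol forming C7–C8 from imide 17 (C6, C7, C11–C13; from 4-methyl hydrogen itaconate) and aldehyde 10 (C8–C10, C14, C1–C3; C10 by Evans allylation, from δ-valerolactone).
5. Ring order: carbocycle (step 23), butenolide (step 28), α-methylene-γ-butyrolactone (step 30).

Assumption (conventions): target locants C1–C15 are used for all intermediates (ring C1–C10; C3 acyloxy carbon; C4=C5 butenolide alkene; C6 and C8 lactone O-bearing carbons; C10 bears C14H2OH; C11/C12/C13 α-methylene lactone carbons, C12 = carbonyl; C15 = butenolide carbonyl). PMB = 4-methoxybenzyl, TBDPS = tert-butyldiphenylsilyl, TBS = tert-butyldimethylsilyl. The C6 descriptor changes from S (22–32) to R (33–44) only because CIP priorities change; the centre is never inverted.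

**Route**

Step 1
Reactants: 1 δ-valerolactone
Product: 2 5-[(4-methoxybenzyl)oxy]pentanoic acid
Conditions: KOH (powder), PMBCl, toluene, reflux; aq. KOH/MeOH; then 1 M HCl
Reagents that add atoms: 4-methoxybenzyl chloride, COc1ccc(CCl)cc1; potassium hydroxide, [K+].[OH-]
Why: Lactone saponification and Williamson etherification of the resulting alkoxide in one pot (any PMB ester is hydrolysed in the basic work-up).

Step 2
Reactants: 2 5-[(4-methoxybenzyl)oxy]pentanoic acid; 3 (S)-4-benzyl-1,3-oxazolidin-2-one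
Product: 5 (S)-4-benzyl-3-[5-(PMB-oxy)pentanoyl]oxazolidin-2-one, via mixed pivalic anhydride 4 (not isolated)
Conditions: PivCl, Et3N, THF, −20 °C; then LiCl, 3, −20 °C → rt
Reagents that add atoms: pivaloyl chloride, CC(C)(C)C(=O)Cl (its atoms stay only in 4)
Why: N-acylation of the oxazolidinone through the mixed anhydride under LiCl/Et3N activation, the standard Evans imide synthesis.

Step 3
Reactants: 5 (S)-4-benzyl-3-[5-(PMB-oxy)pentanoyl]oxazolidin-2-one
Product: 7 (S)-4-benzyl-3-[(2R)-2-allyl-5-(PMB-oxy)pentanoyl]oxazolidin-2-one, via sodium enolate 6 (not isolated)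
Conditions: NaN(SiMe3)2, THF, −78 °C; allyl iodide, −78 → −45 °C
Reagents that add atoms: allyl iodide, C=CCI; sodium bis(trimethylsilyl)amide, C[Si](C)(C)N([Na])[Si](C)(C)C (sodium only in 6)
Why: Evans asymmetric alkylation; the chelated (Z)-enolate is allylated on the face opposite the benzyl group, which sets C10 (2R in the imide).

Step 4
Reactants: 7 (S)-4-benzyl-3-[(2R)-2-allyl-5-(PMB-oxy)pentanoyl]oxazolidin-2-one
Product: 8 (R)-2-allyl-5-(PMB-oxy)pentan-1-ol
Conditions: LiBH4, MeOH (1 equiv), Et2O, 0 °C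
Reagents that add atoms: none
Why: Reductive cleavage of the imide (hydride attack at the exocyclic carbonyl) leaves the stereocentre untouched and returns auxiliary 3.

Step 5
Reactants: 8 (R)-2-allyl-5-(PMB-oxy)pentan-1-ol
Product: 9 (R)-tert-butyl({2-[3-(PMB-oxy)propyl]pent-4-en-1-yl}oxy)diphenylsilane
Conditions: TBDPSCl, imidazole, DMF, rt
Reagents that add atoms: tert-butylchlorodiphenylsilane, CC(C)(C)[Si](Cl)(c1ccccc1)c1ccccc1
Why: Silyl ether formation gives the C14 oxygen a fluoride-labile group that survives all later steps.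

Step 6
Reactants: 9 (R)-tert-butyl({2-[3-(PMB-oxy)propyl]pent-4-en-1-yl}oxy)diphenylsilane
Product: 10 (R)-6-(PMB-oxy)-3-(TBDPS-oxymethyl)hexanal
Conditions: OsO4 (2 mol %), NaIO4 (4 equiv), 2,6-lutidine, dioxane/H2O (3:1), rt
Reagents that add atoms: osmium tetroxide (oxygen carrier), O=[Os](=O)(=O)=O; sodium periodate (terminal oxygen source), [Na+].[O-]I(=O)(=O)=O
Why: Lemieux–Johnson cleavage (dihydroxylation, then glycol cleavage) unveils the C8 aldehyde and spares the PMB arene, which ozone might attack.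

Step 7
Reactants: 11 4-methyl hydrogen itaconate
Product: 12 methyl 3-(hydroxymethyl)but-3-enoate
Conditions: BH3·SMe2 (1.05 equiv), THF, −10 °C → rt; aqueous work-up
Reagents that add atoms: none
Why: Chemoselective borane reduction; the free acid (via its acyloxyborane) is reduced much faster than the methyl ester or the electron-poor alkene.

Step 8
Reactants: 12 methyl 3-(hydroxymethyl)but-3-enoate
Product: 13 methyl 3-(TBDPS-oxymethyl)but-3-enoate
Conditions: TBDPSCl, imidazole, CH2Cl2, 0 °C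
Reagents that add atoms: tert-butylchlorodiphenylsilane, CC(C)(C)[Si](Cl)(c1ccccc1)c1ccccc1
Why: Immediate silyl ether formation prevents lactonisation of the hydroxy ester and masks the C12 oxygen.

Step 9
Reactants: 13 methyl 3-(TBDPS-oxymethyl)but-3-enoate
Product: 14 3-(TBDPS-oxymethyl)but-3-enoic acid
Conditions: LiOH·H2O, THF/H2O (3:1), 0 °C; then 1 M HCl to pH 3
Reagents that add atoms: lithium hydroxide, [Li+].[OH-]
Why: Ester saponification; the cold, short hydroxide treatment leaves the β,γ-alkene out of conjugation.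

Step 10
Reactants: 14 3-(TBDPS-oxymethyl)but-3-enoic acid; 3 (S)-4-benzyl-1,3-oxazolidin-2-one
Product: 17 (S)-4-benzyl-3-[3-(TBDPS-oxymethyl)but-3-enoyl]oxazolidin-2-one, via mixed pivalic anhydride 15 (not isolated), via lithiated oxazolidinone 16 (not isolated)
Conditions: PivCl, Et3N, THF, −78 → 0 °C; separately 3, n-BuLi, THF, −78 °C; combine, −78 → 0 °C
Reagents that add atoms: pivaloyl chloride, CC(C)(C)C(=O)Cl (atoms only in 15); n-butyllithium, CCCC[Li] (lithium only in 16)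
Why: Low-temperature N-acylation of the lithiated oxazolidinone by the mixed anhydride gives the imide without isomerising the β,γ-alkene.

Step 11
Reactants: 17 (S)-4-benzyl-3-[3-(TBDPS-oxymethyl)but-3-enoyl]oxazolidin-2-one; 10 (R)-6-(PMB-oxy)-3-(TBDPS-oxymethyl)hexanal
Product: 19 (S)-4-benzyl-3-{(2S,3R,5R)-3-hydroxy-8-(PMB-oxy)-5-(TBDPS-oxymethyl)-2-[3-(TBDPS-oxy)prop-1-en-2-yl]octanoyl}oxazolidin-2-one, via boron enolate 18 (not isolated)
Conditions: Bu2BOTf, iPr2NEt, CH2Cl2, −78 → 0 °C; 10, −78 → 0 °C; pH 7 buffer, MeOH, 30% H2O2, 0 °C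
Reagents that add atoms: dibutylboron triflate, CCCCB(CCCC)OS(=O)(=O)C(F)(F)F (boron and butyl groups only in 18)
Why: Intermolecular Evans syn-aldol addition; the (Z)-boron enolate reacts at its α-carbon through a closed Zimmerman–Traxler transition state under auxiliary control, joining the two fragments at C7–C8 and setting C7 (S) and C8 (R) as needed for the trans-fused lactone.

Step 12
Reactants: 19 aldol adduct
Product: 20 (2S,3R,5R)-3-hydroxy-N-methoxy-N-methyl-8-(PMB-oxy)-5-(TBDPS-oxymethyl)-2-[3-(TBDPS-oxy)prop-1-en-2-yl]octanamide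
Conditions: MeNHOMe·HCl, AlMe3, CH2Cl2, −20 → 0 °C; aq. potassium sodium tartrate
Reagents that add atoms: N,O-dimethylhydroxylamine hydrochloride, CNOC.Cl
Why: Aluminium-amide transamidation (Weinreb amide formation), assisted by the free β-hydroxyl, releases auxiliary 3 without epimerising C7.

Step 13
Reactants: 20 Weinreb amide
Product: 21 (4S,5R,7R)-5-hydroxy-10-(PMB-oxy)-7-(TBDPS-oxymethyl)-4-[3-(TBDPS-oxy)prop-1-en-2-yl]-1-(trimethylsilyl)dec-1-yn-3-one
Conditions: Me3SiC≡CH, n-BuLi (3 equiv), THF, −78 °C; 20, −78 → −20 °C; AcOH, −78 °C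
Reagents that add atoms: trimethylsilylacetylene (used as its lithium acetylide), C#C[Si](C)(C)C
Why: Acyl substitution of the Weinreb amide by the lithium acetylide (ketone synthesis); the chelated tetrahedral intermediate prevents over-addition and the cold acidic quench protects the ynone and C7.

Step 14
Reactants: 21 β-hydroxy alkynyl ketone
Product: 22 (3S,4S,5R,7R)-10-(PMB-oxy)-7-(TBDPS-oxymethyl)-4-[3-(TBDPS-oxy)prop-1-en-2-yl]-1-(trimethylsilyl)dec-1-yne-3,5-diol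
Conditions: Me4NBH(OAc)3, MeCN/AcOH (1:1), −30 °C
Reagents that add atoms: none
Why: Evans–Saksena reduction; the C8 hydroxyl binds the borohydride and delivers hydride intramolecularly through a chair transition state, giving the 1,3-anti diol and so setting C6.

Step 15
Reactants: 22 anti-diol
Product: 23 (4S,5S,6R)-2,2-dimethyl-6-[(2R)-5-(PMB-oxy)-2-(TBDPS-oxymethyl)pentyl]-5-[3-(TBDPS-oxy)prop-1-en-2-yl]-4-[(trimethylsilyl)ethynyl]-1,3-dioxane
Conditions: 2,2-dimethoxypropane, PPTS (cat.), CH2Cl2, rt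
Reagents that add atoms: 2,2-dimethoxypropane, COC(C)(C)OC
Why: Acetal formation protects O6 and O8 together (the acetonide 13C shifts also confirm the anti relationship).

Step 16
Reactants: 23 silylalkyne acetonide
Product: 24 4-ethynyl analogue of 23 (terminal alkyne)
Conditions: K2CO3, MeOH, rt
Reagents that add atoms: none
Why: Base-mediated protodesilylation of the alkynyl C–Si bond leaves TBDPS ethers, acetonide and PMB ether untouched.

Step 17
Reactants: 24 terminal alkyne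
Product: 26 methyl 3-(dioxan-4-yl)propiolate (24 carrying C≡C–CO2Me), via lithium acetylide 25 (not isolated)
Conditions: n-BuLi, THF, −78 °C; ClCO2Me, −78 → 0 °C
Reagents that add atoms: methyl chloroformate, COC(=O)Cl; n-butyllithium, CCCC[Li] (lithium only in 25)
Why: Acetylide C-acylation installs C15 at the acid oxidation level, which directs the next step electronically.

Step 18
Reactants: 26 ynoate
Product: 28 methyl (E)-2-iodo-3-(dioxan-4-yl)acrylate (CO2Me cis to C6), via vinylstannane 27 (not isolated)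
Conditions: Pd(PPh3)4 (3 mol %), Bu3SnH, THF, 0 °C → rt; then I2, CH2Cl2, 0 °C; aq. Na2S2O3/KF
Reagents that add atoms: tributyltin hydride, CCCC[SnH](CCCC)CCCC (tin only in 27); iodine, [I][I]
Why: Zerovalent-palladium-catalysed syn-hydrostannation of the ynoate puts tin α to the ester and hydrogen on C5, and iododestannylation with retention gives the vinyl iodide with C15 cis to C6, as the butenolide and the E ring alkene require.

Step 19
Reactants: 28 α-iodo enoate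
Product: 29 (E)-2-iodo-3-(dioxan-4-yl)prop-2-en-1-ol
Conditions: iBu2AlH (2.5 equiv), CH2Cl2, −78 °C; aq. potassium sodium tartrate
Reagents that add atoms: none
Why: 1,2-Reduction of the conjugated ester by the aluminium hydride at −78 °C gives the allylic alcohol and leaves the vinyl iodide intact.

Step 20
Reactants: 29 iodo allylic alcohol
Product: 30 TBS ether of 29
Conditions: TBSCl, imidazole, CH2Cl2, rt
Reagents that add atoms: tert-butylchlorodimethylsilane, CC(C)(C)[Si](C)(C)Cl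
Why: Silyl ether formation masks C15–OH during the two oxidations and the ring closure; it is later removed together with the acetonide.

Step 21
Reactants: 30 TBS ether
Product: 31 primary C3 alcohol (30 without PMB)
Conditions: DDQ, CH2Cl2/pH 7 buffer (10:1), 0 °C
Reagents that add atoms: none
Why: Oxidative PMB ether cleavage (single-electron oxidation to the oxocarbenium ion, then hydrolysis) frees only the C3 hydroxyl.

Step 22
Reactants: 31 primary alcohol
Product: 32 C3 aldehyde (iodo-aldehyde)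
Conditions: Dess–Martin periodinane, NaHCO3, CH2Cl2, rt
Reagents that add atoms: none
Why: Dess–Martin oxidation gives the aldehyde under buffered conditions that tolerate the vinyl iodide, silyl ethers and acetonide.

Step 23
Reactants: 32 iodo-aldehyde
Product: 33 macrocyclic allylic alcohol (C3 epimers; 4E,6R,7S,8R,10R; 6,8-acetonide)
Conditions: CrCl2 (8 equiv), NiCl2 (2 mol %), DMSO/THF (3:1), rt, syringe-pump addition to 2 mM
Reagents that add atoms: none
Why: Intramolecular Nozaki–Hiyama–Kishi reaction; nickel-catalysed activation of the vinyl C–I bond, transmetalation to chromium and irreversible addition to the aldehyde at high dilution close the ten-membered ring at C3–C4 with retention of alkene geometry, C3 forming as a mixture that converges in step 24.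

Step 24
Reactants: 33 macrocyclic allylic alcohol
Product: 34 macrocyclic enone (C3 ketone; 4E,6R,7S,8R,10R)
Conditions: Dess–Martin periodinane, NaHCO3, CH2Cl2, rt
Reagents that add atoms: none
Why: Dess–Martin oxidation converges both C3 epimers to one enone, so the facial selectivity of the ring closure is irrelevant.

Step 25
Reactants: 34 macrocyclic enone
Product: 35 (3S)-allylic alcohol
Conditions: (R)-2-methyl-CBS-oxazaborolidine (0.5 equiv), catecholborane, toluene, −78 °C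
Reagents that add atoms: none
Why: Corey–Bakshi–Shibata reduction; the α-branched alkenyl group acts as the large substituent, so the (R)-catalyst delivers hydride to give 3S, and catecholborane does not hydroborate the isolated alkene.

Step 26
Reactants: 35 (3S)-allylic alcohol
Product: 36 (3S)-isobutyrate
Conditions: isobutyric anhydride, Et3N, DMAP (cat.), CH2Cl2, 0 °C → rt
Reagents that add atoms: isobutyric anhydride, CC(C)C(=O)OC(=O)C(C)C
Why: DMAP-catalysed acyl transfer esterifies the secondary allylic alcohol with retention at C3.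

Step 27
Reactants: 36 (3S)-isobutyrate
Product: 37 (3S,4E,6R,7S,8R,10R)-6,8-dihydroxy-4-(hydroxymethyl)-10-(TBDPS-oxymethyl)-7-[3-(TBDPS-oxy)prop-1-en-2-yl]cyclodec-4-en-3-yl isobutyrate
Conditions: CSA (0.2 equiv), MeOH, 0 °C → rt
Reagents that add atoms: none
Why: Acid-catalysed methanolysis removes the acetonide and the primary allylic TBS ether while the TBDPS ethers and the hindered ester persist.

Step 28
Reactants: 37 triol
Product: 40 15,6-olide (butenolide; C8–OH free; both TBDPS ethers kept), via enal 38 (not isolated), via lactol 39 (not isolated)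
Conditions: TEMPO (0.2 equiv), PhI(OAc)2 (2.5 equiv), CH2Cl2, rt
Reagents that add atoms: none
Why: Oxoammonium oxidation picks the only primary alcohol; O6 traps the cis-enal as a lactol that is oxidised to the butenolide (oxidative lactonisation), and O8 has no carbonyl partner because C12 is still silylated.

Step 29
Reactants: 40 butenolide
Product: 41 triol butenolide (free C8–OH; C12–OH; C14–OH)
Conditions: HF·pyridine, pyridine/THF, 0 °C → rt
Reagents that add atoms: none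
Why: Fluoride-mediated desilylation under buffered acidic conditions frees both primary alcohols without base-induced acyl migration or butenolide epimerisation.

Step 30
Reactants: 41 triol butenolide
Product: 44 target CNP0332805.1, via enal 42 (not isolated), via lactol 43 (not isolated)
Conditions: MnO2 (activated, 25 equiv), CH2Cl2, rt
Reagents that add atoms: none
Why: MnO2 oxidises only the allylic C12 alcohol; O8 traps the resulting 2-substituted acrolein as a lactol that is oxidised to the α-methylene-γ-butyrolactone (oxidative lactonisation), with the trans fusion fixed in step 11 and the saturated C14 alcohol untouched.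

**Compound list**
1 | δ-valerolactone | O=C1CCCCO1 | starting material
2 | 5-[(4-methoxybenzyl)oxy]pentanoic acid | COc1ccc(COCCCCC(=O)O)cc1 | intermediate
3 | (S)-4-benzyl-1,3-oxazolidin-2-one | O=C1N[C@@H](Cc2ccccc2)CO1 | starting material
4 | 5-(PMB-oxy)pentanoic pivalic anhydride (not isolated) | COc1ccc(COCCCCC(=O)OC(=O)C(C)(C)C)cc1 | intermediate
5 | (S)-4-benzyl-3-[5-(PMB-oxy)pentanoyl]oxazolidin-2-one | COc1ccc(COCCCCC(=O)N2C(=O)OC[C@@H]2Cc2ccccc2)cc1 | intermediate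
6 | sodium (Z)-enolate of 5 (not isolated) | [Na+].COc1ccc(COCCC/C=C(\[O-])N2C(=O)OC[C@@H]2Cc2ccccc2)cc1 | intermediate
7 | (S)-4-benzyl-3-[(2R)-2-allyl-5-(PMB-oxy)pentanoyl]oxazolidin-2-one | C=CC[C@H](C(=O)N1C(=O)OC[C@@H]1Cc1ccccc1)CCCOCc1ccc(OC)cc1 | intermediate
8 | (R)-2-allyl-5-(PMB-oxy)pentan-1-ol | C=CC[C@H](CO)CCCOCc1ccc(OC)cc1 | intermediate
9 | (R)-tert-butyl({2-[3-(PMB-oxy)propyl]pent-4-en-1-yl}oxy)diphenylsilane | C=CC[C@H](CO[Si](c1ccccc1)(c1ccccc1)C(C)(C)C)CCCOCc1ccc(OC)cc1 | intermediate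
10 | (R)-6-(PMB-oxy)-3-(TBDPS-oxymethyl)hexanal | O=CC[C@H](CO[Si](c1ccccc1)(c1ccccc1)C(C)(C)C)CCCOCc1ccc(OC)cc1 | intermediate
11 | 4-methyl hydrogen itaconate (4-methoxy-2-methylidene-4-oxobutanoic acid) | COC(=O)CC(=C)C(=O)O | starting material
12 | methyl 3-(hydroxymethyl)but-3-enoate | COC(=O)CC(=C)CO | intermediate
13 | methyl 3-(TBDPS-oxymethyl)but-3-enoate | COC(=O)CC(=C)CO[Si](c1ccccc1)(c1ccccc1)C(C)(C)C | intermediate
14 | 3-(TBDPS-oxymethyl)but-3-enoic acid | OC(=O)CC(=C)CO[Si](c1ccccc1)(c1ccccc1)C(C)(C)C | intermediate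
15 | 3-(TBDPS-oxymethyl)but-3-enoic pivalic anhydride (not isolated) | CC(C)(C)C(=O)OC(=O)CC(=C)CO[Si](c1ccccc1)(c1ccccc1)C(C)(C)C | intermediate
16 | N-lithio-(S)-4-benzyloxazolidin-2-one (not isolated) | [Li]N1[C@@H](Cc2ccccc2)COC1=O | intermediate
17 | (S)-4-benzyl-3-[3-(TBDPS-oxymethyl)but-3-enoyl]oxazolidin-2-one | C=C(CO[Si](c1ccccc1)(c1ccccc1)C(C)(C)C)CC(=O)N1C(=O)OC[C@@H]1Cc1ccccc1 | intermediate
18 | (Z)-dibutylboron enolate of 17 (not isolated) | CCCCB(CCCC)O/C(=C\C(=C)CO[Si](c1ccccc1)(c1ccccc1)C(C)(C)C)N1C(=O)OC[C@@H]1Cc1ccccc1 | intermediate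
19 | (S)-4-benzyl-3-{(2S,3R,5R)-3-hydroxy-8-(PMB-oxy)-5-(TBDPS-oxymethyl)-2-[3-(TBDPS-oxy)prop-1-en-2-yl]octanoyl}oxazolidin-2-one | O=C1OC[C@H](Cc2ccccc2)N1C(=O)[C@@H](C(=C)CO[Si](c1ccccc1)(c1ccccc1)C(C)(C)C)[C@H](O)C[C@H](CO[Si](c1ccccc1)(c1ccccc1)C(C)(C)C)CCCOCc1ccc(OC)cc1 | intermediate
20 | (2S,3R,5R)-3-hydroxy-N-methoxy-N-methyl-8-(PMB-oxy)-5-(TBDPS-oxymethyl)-2-[3-(TBDPS-oxy)prop-1-en-2-yl]octanamide | CON(C)C(=O)[C@@H](C(=C)CO[Si](c1ccccc1)(c1ccccc1)C(C)(C)C)[C@H](O)C[C@H](CO[Si](c1ccccc1)(c1ccccc1)C(C)(C)C)CCCOCc1ccc(OC)cc1 | intermediate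
21 | (4S,5R,7R)-5-hydroxy-10-(PMB-oxy)-7-(TBDPS-oxymethyl)-4-[3-(TBDPS-oxy)prop-1-en-2-yl]-1-(trimethylsilyl)dec-1-yn-3-one | C[Si](C)(C)C#CC(=O)[C@@H](C(=C)CO[Si](c1ccccc1)(c1ccccc1)C(C)(C)C)[C@H](O)C[C@H](CO[Si](c1ccccc1)(c1ccccc1)C(C)(C)C)CCCOCc1ccc(OC)cc1 | intermediate
22 | (3S,4S,5R,7R)-10-(PMB-oxy)-7-(TBDPS-oxymethyl)-4-[3-(TBDPS-oxy)prop-1-en-2-yl]-1-(trimethylsilyl)dec-1-yne-3,5-diol (3,5-anti) | C[Si](C)(C)C#C[C@@H](O)[C@@H](C(=C)CO[Si](c1ccccc1)(c1ccccc1)C(C)(C)C)[C@H](O)C[C@H](CO[Si](c1ccccc1)(c1ccccc1)C(C)(C)C)CCCOCc1ccc(OC)cc1 | intermediate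
23 | (4S,5S,6R)-2,2-dimethyl-6-[(2R)-5-(PMB-oxy)-2-(TBDPS-oxymethyl)pentyl]-5-[3-(TBDPS-oxy)prop-1-en-2-yl]-4-[(trimethylsilyl)ethynyl]-1,3-dioxane | C[Si](C)(C)C#C[C@H]1OC(C)(C)O[C@H](C[C@H](CO[Si](c2ccccc2)(c2ccccc2)C(C)(C)C)CCCOCc2ccc(OC)cc2)[C@@H]1C(=C)CO[Si](c2ccccc2)(c2ccccc2)C(C)(C)C | intermediate
24 | 4-ethynyl analogue of 23 (terminal alkyne) | C#C[C@H]1OC(C)(C)O[C@H](C[C@H](CO[Si](c2ccccc2)(c2ccccc2)C(C)(C)C)CCCOCc2ccc(OC)cc2)[C@@H]1C(=C)CO[Si](c2ccccc2)(c2ccccc2)C(C)(C)C | intermediate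
25 | lithium acetylide of 24 (not isolated) | [Li]C#C[C@H]1OC(C)(C)O[C@H](C[C@H](CO[Si](c2ccccc2)(c2ccccc2)C(C)(C)C)CCCOCc2ccc(OC)cc2)[C@@H]1C(=C)CO[Si](c2ccccc2)(c2ccccc2)C(C)(C)C | intermediate
26 | methyl 3-(dioxan-4-yl)propiolate (24 carrying C≡C–CO2Me) | COC(=O)C#C[C@H]1OC(C)(C)O[C@H](C[C@H](CO[Si](c2ccccc2)(c2ccccc2)C(C)(C)C)CCCOCc2ccc(OC)cc2)[C@@H]1C(=C)CO[Si](c2ccccc2)(c2ccccc2)C(C)(C)C | intermediate
27 | methyl (E)-3-(dioxan-4-yl)-2-(tributylstannyl)acrylate (not isolated) | COC(=O)/C(=C\[C@H]1OC(C)(C)O[C@H](C[C@H](CO[Si](c2ccccc2)(c2ccccc2)C(C)(C)C)CCCOCc2ccc(OC)cc2)[C@@H]1C(=C)CO[Si](c2ccccc2)(c2ccccc2)C(C)(C)C)[Sn](CCCC)(CCCC)CCCC | intermediate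
28 | methyl (E)-2-iodo-3-(dioxan-4-yl)acrylate (CO2Me cis to C6) | COC(=O)/C(I)=C\[C@H]1OC(C)(C)O[C@H](C[C@H](CO[Si](c2ccccc2)(c2ccccc2)C(C)(C)C)CCCOCc2ccc(OC)cc2)[C@@H]1C(=C)CO[Si](c2ccccc2)(c2ccccc2)C(C)(C)C | intermediate
29 | (E)-2-iodo-3-(dioxan-4-yl)prop-2-en-1-ol | OC/C(I)=C\[C@H]1OC(C)(C)O[C@H](C[C@H](CO[Si](c2ccccc2)(c2ccccc2)C(C)(C)C)CCCOCc2ccc(OC)cc2)[C@@H]1C(=C)CO[Si](c2ccccc2)(c2ccccc2)C(C)(C)C | intermediate
30 | TBS ether of 29 | CC(C)(C)[Si](C)(C)OC/C(I)=C\[C@H]1OC(C)(C)O[C@H](C[C@H](CO[Si](c2ccccc2)(c2ccccc2)C(C)(C)C)CCCOCc2ccc(OC)cc2)[C@@H]1C(=C)CO[Si](c2ccccc2)(c2ccccc2)C(C)(C)C | intermediate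
31 | primary C3 alcohol (30 without PMB) | CC(C)(C)[Si](C)(C)OC/C(I)=C\[C@H]1OC(C)(C)O[C@H](C[C@H](CO[Si](c2ccccc2)(c2ccccc2)C(C)(C)C)CCCO)[C@@H]1C(=C)CO[Si](c2ccccc2)(c2ccccc2)C(C)(C)C | intermediate
32 | C3 aldehyde (iodo-aldehyde) | CC(C)(C)[Si](C)(C)OC/C(I)=C\[C@H]1OC(C)(C)O[C@H](C[C@H](CO[Si](c2ccccc2)(c2ccccc2)C(C)(C)C)CCC=O)[C@@H]1C(=C)CO[Si](c2ccccc2)(c2ccccc2)C(C)(C)C | intermediate
33 | (4E,6R,7S,8R,10R)-6,8-O-isopropylidene-4-(TBS-oxymethyl)-10-(TBDPS-oxymethyl)-7-[3-(TBDPS-oxy)prop-1-en-2-yl]cyclodec-4-ene-3,6,8-triol, C3 epimers (target locants) | OC1CC[C@@H](CO[Si](c3ccccc3)(c3ccccc3)C(C)(C)C)C[C@H]2OC(C)(C)O[C@H](/C=C1\CO[Si](C)(C)C(C)(C)C)[C@H]2C(=C)CO[Si](c3ccccc3)(c3ccccc3)C(C)(C)C | intermediate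
34 | corresponding cyclodec-4-en-3-one (macrocyclic enone) | O=C1CC[C@@H](CO[Si](c3ccccc3)(c3ccccc3)C(C)(C)C)C[C@H]2OC(C)(C)O[C@H](/C=C1\CO[Si](C)(C)C(C)(C)C)[C@H]2C(=C)CO[Si](c3ccccc3)(c3ccccc3)C(C)(C)C | intermediate
35 | (3S)-alcohol of 33 | O[C@H]1CC[C@@H](CO[Si](c3ccccc3)(c3ccccc3)C(C)(C)C)C[C@H]2OC(C)(C)O[C@H](/C=C1\CO[Si](C)(C)C(C)(C)C)[C@H]2C(=C)CO[Si](c3ccccc3)(c3ccccc3)C(C)(C)C | intermediate
36 | 3-O-isobutyrate of 35 | CC(C)C(=O)O[C@H]1CC[C@@H](CO[Si](c3ccccc3)(c3ccccc3)C(C)(C)C)C[C@H]2OC(C)(C)O[C@H](/C=C1\CO[Si](C)(C)C(C)(C)C)[C@H]2C(=C)CO[Si](c3ccccc3)(c3ccccc3)C(C)(C)C | intermediate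
37 | (3S,4E,6R,7S,8R,10R)-6,8-dihydroxy-4-(hydroxymethyl)-10-(TBDPS-oxymethyl)-7-[3-(TBDPS-oxy)prop-1-en-2-yl]cyclodec-4-en-3-yl isobutyrate | CC(C)C(=O)O[C@H]1CC[C@@H](CO[Si](c2ccccc2)(c2ccccc2)C(C)(C)C)C[C@@H](O)[C@H](C(=C)CO[Si](c2ccccc2)(c2ccccc2)C(C)(C)C)[C@H](O)/C=C1\CO | intermediate
38 | C15 aldehyde of 37 (not isolated) | CC(C)C(=O)O[C@H]1CC[C@@H](CO[Si](c2ccccc2)(c2ccccc2)C(C)(C)C)C[C@@H](O)[C@H](C(=C)CO[Si](c2ccccc2)(c2ccccc2)C(C)(C)C)[C@H](O)/C=C1\C=O | intermediate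
39 | 15,6-lactol of 38 (not isolated) | CC(C)C(=O)O[C@H]1CC[C@@H](CO[Si](c3ccccc3)(c3ccccc3)C(C)(C)C)C[C@@H](O)[C@H](C(=C)CO[Si](c3ccccc3)(c3ccccc3)C(C)(C)C)[C@@H]2OC(O)C1=C2 | intermediate
40 | 15,6-olide (butenolide): 3-isobutyryloxy; 8-hydroxy; 10-CH2OTBDPS; 7-[3-(TBDPS-oxy)prop-1-en-2-yl] (3S,6R,7S,8R,10R) | CC(C)C(=O)O[C@H]1CC[C@@H](CO[Si](c3ccccc3)(c3ccccc3)C(C)(C)C)C[C@@H](O)[C@H](C(=C)CO[Si](c3ccccc3)(c3ccccc3)C(C)(C)C)[C@@H]2OC(=O)C1=C2 | intermediate
41 | 40 with both TBDPS groups removed (free C8–OH, C12–OH, C14–OH) | CC(C)C(=O)O[C@H]1CC[C@@H](CO)C[C@@H](O)[C@H](C(=C)CO)[C@@H]2OC(=O)C1=C2 | intermediate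
42 | C12 aldehyde of 41 (not isolated) | CC(C)C(=O)O[C@H]1CC[C@@H](CO)C[C@@H](O)[C@H](C(=C)C=O)[C@@H]2OC(=O)C1=C2 | intermediate
43 | 12,8-lactol of 42 (not isolated) | CC(C)C(=O)O[C@H]1CC[C@@H](CO)C[C@H]3OC(O)C(=C)[C@@H]3[C@@H]2OC(=O)C1=C2 | intermediate
44 | CNP0332805.1, (3S,6R,7S,8R,10R)-3-isobutyryloxy-14-hydroxy-germacr-4-ene-12,8:15,6-diolide with 11(13)-methylene | C=C1C(=O)O[C@@H]2C[C@H](CO)CC[C@H](OC(=O)C(C)C)C3=C[C@@H](OC3=O)[C@@H]12 | target

**Totals and risks**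
Total steps: 30. Longest linear sequence: 26 steps (steps 1–6, then 11–30, from δ-valerolactone); the imide branch (steps 7–10) adds 4 steps.

Most likely to fail, step 23 (ten-membered ring closure; oligomerisation or slow cyclisation): the fallback sets out from 31 and returns at 34. Alcohol 31 is oxidised (TEMPO, PhI(OAc)2, MeCN/H2O) to the carboxylic acid F3 and coupled with MeNHOMe·HCl (EDC·HCl, iPr2NEt, DMAP) to the Weinreb amide F4. Iodine–lithium exchange (t-BuLi, 2.1 equiv, THF, −78 °C, 1 mM) followed by intramolecular acyl substitution on the amide closes the ring anionically and gives ketone 34 directly, with no chromium and no C3 carbinol stage.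

Second, step 25 (facial control on a macrocyclic enone may be overridden by the ring conformation): the fallback sets out from 34 and returns at 36. Substrate-controlled Luche reduction (NaBH4, CeCl3·7H2O, MeOH, −78 °C) is used instead; if it, or the CBS step, gives the (3R)-alcohol F5, Mitsunobu esterification with isobutyric acid (PPh3, DIAD, toluene, 0 °C) inverts C3 and gives the (3S)-isobutyrate 36 directly.

Third, step 14 (directed reduction of an electrophilic alkynyl ketone may lose anti selectivity through undirected hydride transfer): the fallback sets out from 21 and returns at 22. The C8 hydroxyl is silylated (TESOTf, 2,6-lutidine, CH2Cl2, −78 °C) to the triethylsilyl ether F1. Reagent-controlled transfer hydrogenation with RuCl[(S,S)-TsDPEN](p-cymene) in iPrOH (alkynyl group in the role of the aryl group) gives the (6S)-propargylic alcohol F2, and PPTS/MeOH removes the triethylsilyl group to give diol 22.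

**Further compounds**
F1 | step 14 | C8-O-triethylsilyl ether of ynone 21 | C[Si](C)(C)C#CC(=O)[C@@H](C(=C)CO[Si](c1ccccc1)(c1ccccc1)C(C)(C)C)[C@H](O[Si](CC)(CC)CC)C[C@H](CO[Si](c1ccccc1)(c1ccccc1)C(C)(C)C)CCCOCc1ccc(OC)cc1
F2 | step 14 | (6S)-propargylic alcohol with C8-O-triethylsilyl ether | C[Si](C)(C)C#C[C@@H](O)[C@@H](C(=C)CO[Si](c1ccccc1)(c1ccccc1)C(C)(C)C)[C@H](O[Si](CC)(CC)CC)C[C@H](CO[Si](c1ccccc1)(c1ccccc1)C(C)(C)C)CCCOCc1ccc(OC)cc1
F3 | step 23 | C3 carboxylic acid from 31 | CC(C)(C)[Si](C)(C)OC/C(I)=C\[C@H]1OC(C)(C)O[C@H](C[C@H](CO[Si](c2ccccc2)(c2ccccc2)C(C)(C)C)CCC(=O)O)[C@@H]1C(=C)CO[Si](c2ccccc2)(c2ccccc2)C(C)(C)C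
F4 | step 23 | C3 Weinreb amide (N-methoxy-N-methylamide of F3) | CC(C)(C)[Si](C)(C)OC/C(I)=C\[C@H]1OC(C)(C)O[C@H](C[C@H](CO[Si](c2ccccc2)(c2ccccc2)C(C)(C)C)CCC(=O)N(C)OC)[C@@H]1C(=C)CO[Si](c2ccccc2)(c2ccccc2)C(C)(C)C
F5 | step 25 | (3R)-epimer of alcohol 35 | O[C@@H]1CC[C@@H](CO[Si](c3ccccc3)(c3ccccc3)C(C)(C)C)C[C@H]2OC(C)(C)O[C@H](/C=C1\CO[Si](C)(C)C(C)(C)C)[C@H]2C(=C)CO[Si](c3ccccc3)(c3ccccc3)C(C)(C)C
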